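At the charge, reagent is lost to the homo dimer at 0.686 h⁻¹, faster than it can react with dissolved substrate even at saturation, 0.372 h⁻¹, and faster than it decays to side product A, 0.332 h⁻¹.

solid substrate 0.050 M; reagent 0.0900 M; time 8.0 h

    dissolved substrate + reagent → target (k1 = 12.0 M⁻¹ h⁻¹)
    2 reagent → homo dimer (k2 = 3.81 M⁻¹ h⁻¹)
    solid substrate + target → side product B (k3 = 6.12 M⁻¹ h⁻¹)
    solid substrate ⇌ dissolved substrate, rate k4*(cs4 - [dissolved substrate]) while solid is left; crystals form when [dissolved substrate] > cs4 (cs4 = 31 mM, k4 = 3.63 h⁻¹)
    reagent → side product A (k5 = 0.332 h⁻¹)

- percentages count the solid substrate that a species holds: one side product B counts as two
- for a step with 2 of a species take k times the square, and two of it per event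
- solid, in amounts per volume of the solution: solid substrate
- at the start none of the solid substrate is in solution
- run time (flask): 8.0 h

- ochre: doubling the solubility in step 4, all else as stated
- grey: doubling the dissolution coefficient of step 4, all else as stated
- amber: doubling the amount of reagent, all else as stated

* how much target there is at 8.0 h, in percent of the solid substrate charged
* the change that raises the amount of target at 8.0 h, in percent of the solid substrate charged most ("none" if none brings more than 2 percentage points) (ochre / grey / amber / none)
* amount of target at 8.0 h, in percent of the solid substrate charged, after grey

Time can be removed from the question. Dividing the rate of target formation by the rate of reagent loss tells what each spent reagent yields. If dissolved substrate stays at its solubility, 62.0 % of the charge, integrating that ratio as reagent falls gives 66.4 % target.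

But the solution is drained while it is refilled. Balancing dissolution against consumption at the charged reagent puts dissolved substrate at 47.8 % of the charge. At that level, the reagent share, a selectivity factor, is the fraction of spent reagent becoming target once dimerisation has faded: 46.3 %. With dimerisation included, the integral falls to 56.1 %.

The solution also starts empty, which withholds up to 11.0 % of target. Yet the reagent spared is not lost: it stands near its charge, where dimerisation still takes its part, so it yields 22.0 %, less than the reagent share, and this reckoning commits to 47.6 %. One doubt stays open: it omits the attack of solid on target, whose half-life of 2.3 h is shorter than the run, although that step acts solely while solid remains.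

The forecast gave 49 % (44 % to 54 %), slightly above this reckoning, and 53.5 % (48 % to 59 %) after grey. It chose amber, on the ground that “dimerisation and its first-order loss consume most of it within about 2 h”.

The simulation gives 50.1 %, and 55.3 % after grey. It ranks amber first, with gains of 18 percentage points for amber, 11 points for ochre and 5.2 points for grey.

The flask has nearly come to rest at 8.00 h, with 0.32 % of its reagent left. At the reagent share, that remainder is worth 0.268 % of the solid charge, and at 80.0 h target reads 50.4 %. In the neighbour with 0.36 M of reagent, the same steps give a dissolved level of 28.3 %, a share of 33.8 % and 68.6 % target, against 80.9 % simulated.

All constants are invented; what happens was integrated by code.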